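Assumption: the target has no stereocentre and no stereogenic double bond (both quaternary carbons carry two methyl groups, the prenyl alkene ends in two methyl groups, the vinyl group is terminal), so the compound is achiral and only constitution has to be controlled. The two partners of the key step and its product were checked atom by atom against the target and need no structural correction.

## Structural features

The target is a flavone, a 4H-chromen-4-one whose benzo ring A carries hydroxyls on C5 and C7, the ring oxygen O1 on C8a and a 3-methylbut-2-enyl (prenyl) group on C8. C2 of the pyranone ring C is bonded to C1' of ring B. Ring B is a resorcinol with hydroxyls on C2' and C4' and a 2-methylbut-3-en-2-yl (1,1-dimethylallyl) group on C5', so a quaternary benzylic carbon sits ortho to the C4' hydroxyl. There are no stereocentres, hence none adjacent to one another.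

The fragile pairings are the C8 prenyl group next to the 7-OH (acid closes it to a 2,2-dimethylchroman) and the C5' dimethylallyl group next to the 4'-OH (acid closes it to a dihydrobenzofuran, and heat on the free phenol causes abnormal-Claisen drift). The free polyphenol is also sensitive to air in base. The real difficulty is regiochemical: C8 rather than C6 on ring A, C5' with an all-carbon quaternary centre on ring B, and the differentiation of four phenols, of which the 5-OH chelated to C4=O is the least reactive.

The key step uses the fact that C4a, C8a and O1 belong to a threefold-symmetric 1,3,5-trioxygenated benzene. The unit C2–C3–C4 with ring B attached is an aroylacetate, so C4a–C4 and O1–C2 can be made with no regiochemical question on ring A.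

## Logic of the disconnections

19 to 18. The three O–CH2 acetal bonds on O7, O2' and O4' are cut last. This keeps every phenol that could close onto a neighbouring allyl group capped through the whole route, so the final operation only unmasks. The forward step must use acid mild enough to exchange the acetals without protonating the trisubstituted alkene on C8.

18 to 15. The C8–CH2 bond of the prenyl group is traced back through two [3,3] shifts (17, then 16) to the O5–CH2 allyl ether bond of 15. Direct C-alkylation cannot tell C8 from C6. O5 is the one oxygen that forms a chelate with C4=O, so a lanthanide can activate its ether, and its ortho carbon C6 relays the allyl unit to C8 with the normal prenyl connectivity restored. The C8 problem thus becomes a chemoselective O-alkylation. The demand is that the Cope shift of 16 outruns its enolisation and that only O5 carries an allyl group.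

15 to 14 and 2, then 14 to 13. The O5–C(allyl) bond and the O7–CH2 acetal bond are cut in that order. The two hydroxyls of 13 differ because 5-OH is hydrogen-bonded to C4=O, so the free 7-OH is capped first and the chelated one alkylated second. Using the same acetal on O7 as on ring B gives a single final deprotection and an ether that survives the carbonate base of the O5 alkylation; a silyl ether on O7 was rejected on both counts. The forward demand is clean mono-protection of 13.

13 to 9 and 10 (through 12 and 11). The bonds C4a–C4 and O1–C2 are cut. This removes the pyranone ring in one operation, returns ring A to a symmetric building block that needs no protection, and leaves all of ring B, including its quaternary carbon, in 9. The forward step must run without acid so that the pyranone and not the isomeric coumarin forms. O2' of 9 must be capped, because a free O2' would capture the ketene and compete in the cyclodehydration. O4' must be capped because a free phenol ortho to the dimethylallyl group would not tolerate the temperature. The two acetals on 9 are therefore a requirement of the step, and the price is that they must survive a short period near 240 °C.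

9 to 7 and 8. The C3–C4 bond between the methyl carbon of the aryl ketone and a carbonate carbon is cut. One partner cannot enolise, so the crossed Claisen condensation has a single direction; the demand is that no acidic OH remains, which 7 satisfies.

7 to 6 to 4 (through 5). The O4–CH2 acetal is removed and the aryl C5–C(quaternary) bond is traced back by a [3,3] shift to the O4–CH2 allyl ether bond. The aromatic Claisen rearrangement inverts the allyl unit, so a primary prenyl ether delivers the tertiary carbon to the ring. The demand is migration to C5 and not C3; O2 is capped so that the chelate that would bias the shift towards C3 is absent and C3 is the more crowded site.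

4 to 3 to 1 and 2. The O2–CH2 acetal bond and the O4–CH2 allyl bond are cut. In 1 the 2-OH is chelated to the acetyl group, so carbonate alkylates O4 only and a hydride base is then needed for O2.

## Other disconnections considered

Alternative 1: The cut is through the B-ring bonds C1'–C2' and C5'–C6', so that ring B is assembled last from an alkyne and a four-carbon diene. In the forward step 2-ethynyl-5,7-bis(methoxymethoxy)-8-(3-methylbut-2-enyl)-4H-chromen-4-one A1 would undergo a Diels–Alder reaction with 1-methoxy-5,5-dimethyl-1,3-bis(trimethylsilyloxy)hepta-1,3,6-triene A2. 1,4-Elimination of the methoxy group and desilylation would then give the 5,7-bis-acetal A3 with a free B-ring resorcinol.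
- In favour: the polarity match (nucleophilic C4 of A2 onto the terminal alkyne carbon) fixes the 2',4'-dioxygen and 5'-alkyl pattern, and the quaternary carbon comes from aliphatic chemistry with no aromatic Claisen step.
- Where it is better: no step near 240 °C with acetals present.
- Against: the bond-forming diene terminus bears a tertiary alkyl group and should react slowly. The alkyne is only vinylogously activated, and conjugate addition to the pyranone competes. A1 must already carry the C8 prenyl group, so the C6/C8 problem is moved and not solved.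
- Comparison: on structure the two plans define ring B equally well. Mechanistically the chosen step joins a symmetric nucleophile to an unhindered electrophile, whereas this one must form a bond at a neopentyl-like carbon. On step economy it should be several steps longer, because A1 and A2 each need their own sequence and an acid deprotection still follows.

Alternative 2: The cut is the A-ring bond C4a–C5 (equivalent to C4a–C8a at that stage), which unravels ring A to a linear polyketide. In the forward step methyl 9-[2,4-bis(methoxymethoxy)-5-(2-methylbut-3-en-2-yl)phenyl]-3,5,7,9-tetraoxononanoate A4 would close under base in the Claisen mode, C6 attacking the ester carbon. The product is 1-[2,4-bis(methoxymethoxy)-5-(2-methylbut-3-en-2-yl)phenyl]-3-(2,4,6-trihydroxyphenyl)propane-1,3-dione A5, which is the same compound as 12 and would cyclodehydrate to 13.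
- In favour: the closure is regiochemically neutral for the same symmetry reason, and the acetals are stable to base.
- Where it is better: it reaches 12 near room temperature, with no thermal stress on the acetals or the dimethylallyl group.
- Against: A4 needs polyanion chemistry to assemble, and several enolate/carbonyl pairings compete (aldol-mode closure of C2 onto the C7 carbonyl, O-cyclisations), so the mode depends finely on base and counter-ion. It also builds a benzene ring that is available as 10.
- Comparison: structurally the two plans are equal from 12 onwards, and steps 7 to 10 would be unchanged. Mechanistically the chosen step forms one irreversible C–C bond to a preformed ring, while this one must select one closure among several. On step economy it is worse by the chain-assembly steps.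

Alternative 3: The cuts are C4a–C4, C4–C3 and O1–C2. They divide the target into 2-iodo-3,5-bis(methoxymethoxy)-6-(3-methylbut-2-enyl)phenol A6, a one-carbon carbonyl unit from a carbonylating atmosphere, and 1-ethynyl-2,4-bis(methoxymethoxy)-5-(2-methylbut-3-en-2-yl)benzene A7. Palladium-catalysed carbonylative Sonogashira coupling in a secondary amine would give 1-[2-hydroxy-4,6-bis(methoxymethoxy)-3-(3-methylbut-2-enyl)phenyl]-3-[2,4-bis(methoxymethoxy)-5-(2-methylbut-3-en-2-yl)phenyl]prop-2-yn-1-one A8. This would close 6-endo at O1–C2 to the tetra-acetal of the target A9.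
- In favour: both allyl groups are in place before the union, so no sigmatropic step is needed on the flavone, and C8 is settled on a small arene.
- Where it is better or equal: it is the most convergent plan and runs at mild temperature, both better than the chosen plan. The final acid deprotection carries the same risk as in the chosen plan.
- Against: A6 is a hexasubstituted benzene that needs three differentiated oxygens, a poorly selective C-prenylation and a regioselective iodination. Its iodine is flanked by two ortho oxygens, which slows oxidative addition and favours coupling without carbonyl insertion, and 5-exo closure competes with 6-endo. A7 needs extra homologation steps from 7.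
- Comparison: structurally this plan fixes C8 early and the chosen plan fixes it late; ring B has the same origin in both. Mechanistically it has two selectivity issues in a three-component metal-catalysed step, against one thermal-tolerance issue in the chosen step. Its longest linear sequence could be shorter, but the total step count is higher and A6 is the weak link.

Key step: step 6

## Route

Step 1
Reactants: 1 1-(2,4-dihydroxyphenyl)ethanone (2,4-dihydroxyacetophenone); 2 1-bromo-3-methylbut-2-ene (prenyl bromide)
Product: 3 1-[2-hydroxy-4-(3-methylbut-2-enyloxy)phenyl]ethanone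
Conditions: K2CO3 (1.2 equiv), acetone, reflux
Reagents that add atoms: prenyl bromide 2, CC(C)=CCBr
Why: Williamson etherification; the 2-OH is held in a hydrogen bond to the acetyl oxygen and is the weaker nucleophile under carbonate, so SN2 alkylation at the primary allylic bromide should stop at O4.

Step 2
Reactants: 3 1-[2-hydroxy-4-(3-methylbut-2-enyloxy)phenyl]ethanone
Product: 4 1-[2-(methoxymethoxy)-4-(3-methylbut-2-enyloxy)phenyl]ethanone
Conditions: NaH, MOMCl, THF–DMF, 0 °C to rt
Reagents that add atoms: chloromethyl methyl ether (MOMCl), COCCl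
Why: Irreversible deprotonation breaks the chelate and the phenoxide is O-alkylated by the α-chloro ether; capping O2 is what directs the next step to C5.

Step 3
Reactants: 4 1-[2-(methoxymethoxy)-4-(3-methylbut-2-enyloxy)phenyl]ethanone
Product: 6 1-[4-hydroxy-2-(methoxymethoxy)-5-(2-methylbut-3-en-2-yl)phenyl]ethanone, via cyclohexadienone 5 (not isolated)
Conditions: EtOH–H2O (4:1), sealed tube, 130 °C
Reagents that add atoms: none
Why: Aromatic Claisen rearrangement ([3,3], chair transition state) delivers the tertiary allyl terminus to the ring and dienone 5 enolises to the phenol, its transient stereocentre being lost. With O2 capped there is no chelate-induced bias towards C3, which is also flanked by two oxygen substituents, so the shift should go to the open C5. The aqueous medium lowers the temperature needed and limits abnormal-Claisen drift of the product.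

Step 4
Reactants: 6 1-[4-hydroxy-2-(methoxymethoxy)-5-(2-methylbut-3-en-2-yl)phenyl]ethanone
Product: 7 1-[2,4-bis(methoxymethoxy)-5-(2-methylbut-3-en-2-yl)phenyl]ethanone
Conditions: MOMCl, K2CO3, acetone, rt to 50 °C
Reagents that add atoms: chloromethyl methyl ether (MOMCl), COCCl
Why: O-Alkylation of the acidic para-acyl phenol; this caps the phenol ortho to the dimethylallyl group before strong base or heat is applied.

Step 5
Reactants: 7 1-[2,4-bis(methoxymethoxy)-5-(2-methylbut-3-en-2-yl)phenyl]ethanone; 8 diethyl carbonate
Product: 9 ethyl 3-[2,4-bis(methoxymethoxy)-5-(2-methylbut-3-en-2-yl)phenyl]-3-oxopropanoate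
Conditions: NaH (3 equiv), (EtO)2CO (excess), toluene, 100 °C; AcOH quench at 0 °C
Reagents that add atoms: diethyl carbonate 8, CCOC(=O)OCC
Why: Crossed Claisen condensation; the methyl ketone enolate attacks the non-enolisable carbonate and deprotonation of the β-keto ester drives the equilibrium, with no other acidic site present.

Step 6
Reactants: 9 ethyl 3-[2,4-bis(methoxymethoxy)-5-(2-methylbut-3-en-2-yl)phenyl]-3-oxopropanoate; 10 benzene-1,3,5-triol (phloroglucinol)
Product: 13 2-[2,4-bis(methoxymethoxy)-5-(2-methylbut-3-en-2-yl)phenyl]-5,7-dihydroxy-4H-chromen-4-one, via aroylketene 11 (not isolated), via 1,3-diketone 12 (not isolated)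
Conditions: 10 (3 equiv), neat melt, Ar, 240 °C, 5–10 min (microwave or preheated bath), volatiles vented
Reagents that add atoms: none
Why: Heating should expel ethanol from the enol form of 9 to give aroylketene 11, whose ketene carbon is attacked by a ring carbon of 10 (a strongly C-nucleophilic, enol-like arene); tautomerisation then gives the chelated 1,3-diketone 12 and forms C4a–C4. O-Acylation of 10, where it occurs, is reversible at this temperature because aryl β-keto esters release the ketene again, whereas C-acylation is not reversed. One of the two equivalent ortho hydroxyls of 12 then adds to the B-ring ketone in a 6-exo-trig closure and the hemiketal loses water, which forms O1–C2 and the aromatic 4-pyranone, the only ring closed. No stereocentre is created. The closest known reaction type is the uncatalysed thermal condensation of polyhydric phenols with β-keto esters (Mentzer pyranone synthesis), which is established for 10 with aroylacetates under brief neat heating. Ring fusion needs no regiocontrol because all ring carbons and hydroxyls of 10 are equivalent, and the excess of 10 guards against a second annulation on the product. The selectivity that matters is pyranone against 4-arylcoumarin: coumarin (Pechmann) closure needs acid to make the ketone carbon the electrophile towards the arene, while in an acid-free melt the acyl carbon of the ketene is the electrophile, so the ester-derived carbon ends up as C4 on C4a. The acetal on O2' prevents that oxygen from capturing the ketene or joining the cyclodehydration, and the acetal on O4' keeps the neighbouring dimethylallyl group out of phenol-driven rearrangement at this temperature.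

Step 7
Reactants: 13 2-[2,4-bis(methoxymethoxy)-5-(2-methylbut-3-en-2-yl)phenyl]-5,7-dihydroxy-4H-chromen-4-one
Product: 14 2-[2,4-bis(methoxymethoxy)-5-(2-methylbut-3-en-2-yl)phenyl]-5-hydroxy-7-(methoxymethoxy)-4H-chromen-4-one
Conditions: MOMCl (1.1 equiv), i-Pr2NEt, CH2Cl2, 0 °C
Reagents that add atoms: chloromethyl methyl ether (MOMCl), COCCl
Why: Selective O-acetalisation; the 7-OH is the more acidic and the only non-chelated hydroxyl, so one equivalent of chloride with an amine base should stop there. The acetal matches those on ring B, so one operation removes all three at the end.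

Step 8
Reactants: 14 2-[2,4-bis(methoxymethoxy)-5-(2-methylbut-3-en-2-yl)phenyl]-5-hydroxy-7-(methoxymethoxy)-4H-chromen-4-one; 2 1-bromo-3-methylbut-2-ene (prenyl bromide)
Product: 15 2-[2,4-bis(methoxymethoxy)-5-(2-methylbut-3-en-2-yl)phenyl]-7-(methoxymethoxy)-5-(3-methylbut-2-enyloxy)-4H-chromen-4-one
Conditions: K2CO3, DMF, rt to 40 °C
Reagents that add atoms: prenyl bromide 2, CC(C)=CCBr
Why: Williamson etherification of the chelated 5-OH, the only free hydroxyl left; carbonate in a dipolar solvent breaks the hydrogen bond and the primary allylic bromide reacts at oxygen by SN2, the acetals being inert to base.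

Step 9
Reactants: 15 2-[2,4-bis(methoxymethoxy)-5-(2-methylbut-3-en-2-yl)phenyl]-7-(methoxymethoxy)-5-(3-methylbut-2-enyloxy)-4H-chromen-4-one
Product: 18 2-[2,4-bis(methoxymethoxy)-5-(2-methylbut-3-en-2-yl)phenyl]-5-hydroxy-7-(methoxymethoxy)-8-(3-methylbut-2-enyl)-4H-chromen-4-one, via ortho-dienone 16 (not isolated), via para-dienone 17 (not isolated)
Conditions: Eu(fod)3 (10 mol %), NaHCO3, PhCl, 85 °C
Reagents that add atoms: none
Why: Lanthanide-catalysed para-Claisen–Cope rearrangement; Eu(III) bound at O5/C4=O accelerates the [3,3] shift to C6, giving 16. The 1,5-diene of 16 (C8=C7–C6–CMe2–CH=CH2) then undergoes a Cope shift to C8, which relieves crowding at C6 and restores the normal prenyl connectivity in 17; enolisation gives 18 and removes the transient stereocentres. NaHCO3 guards the allyl ether against acid-induced cleavage.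

Step 10
Reactants: 18 2-[2,4-bis(methoxymethoxy)-5-(2-methylbut-3-en-2-yl)phenyl]-5-hydroxy-7-(methoxymethoxy)-8-(3-methylbut-2-enyl)-4H-chromen-4-one
Product: 19 2-[2,4-dihydroxy-5-(2-methylbut-3-en-2-yl)phenyl]-5,7-dihydroxy-8-(3-methylbut-2-enyl)-4H-chromen-4-one
Conditions: 3 M aq HCl (cat. to few equiv), MeOH, degassed, 40 °C
Reagents that add atoms: none
Why: Acid-catalysed acetal exchange with methanol releases the three phenols. Dilute acid at mild temperature is chosen because the acetal oxygens are protonated far more readily than the trisubstituted alkene, whose protonation would lead to chroman closure.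

## Compound list

1 | 1-(2,4-dihydroxyphenyl)ethanone (2,4-dihydroxyacetophenone) | CC(=O)c1ccc(O)cc1O | starting material
2 | 1-bromo-3-methylbut-2-ene (prenyl bromide) | CC(C)=CCBr | starting material
3 | 1-[2-hydroxy-4-(3-methylbut-2-enyloxy)phenyl]ethanone | CC(=O)c1ccc(OCC=C(C)C)cc1O | intermediate
4 | 1-[2-(methoxymethoxy)-4-(3-methylbut-2-enyloxy)phenyl]ethanone | CC(=O)c1ccc(OCC=C(C)C)cc1OCOC | intermediate
5 | 4-acetyl-3-(methoxymethoxy)-6-(2-methylbut-3-en-2-yl)cyclohexa-2,4-dien-1-one (racemic, formed in step 3, not isolated) | CC(=O)C1=CC(C(C)(C)C=C)C(=O)C=C1OCOC | intermediate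
6 | 1-[4-hydroxy-2-(methoxymethoxy)-5-(2-methylbut-3-en-2-yl)phenyl]ethanone | CC(=O)c1cc(C(C)(C)C=C)c(O)cc1OCOC | intermediate
7 | 1-[2,4-bis(methoxymethoxy)-5-(2-methylbut-3-en-2-yl)phenyl]ethanone | CC(=O)c1cc(C(C)(C)C=C)c(OCOC)cc1OCOC | intermediate
8 | diethyl carbonate | CCOC(=O)OCC | starting material
9 | ethyl 3-[2,4-bis(methoxymethoxy)-5-(2-methylbut-3-en-2-yl)phenyl]-3-oxopropanoate | CCOC(=O)CC(=O)c1cc(C(C)(C)C=C)c(OCOC)cc1OCOC | intermediate
10 | benzene-1,3,5-triol (phloroglucinol) | Oc1cc(O)cc(O)c1 | starting material
11 | 3-[2,4-bis(methoxymethoxy)-5-(2-methylbut-3-en-2-yl)phenyl]-3-oxoprop-1-en-1-one (aroylketene, formed in step 6, not isolated) | O=C=CC(=O)c1cc(C(C)(C)C=C)c(OCOC)cc1OCOC | intermediate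
12 | 1-[2,4-bis(methoxymethoxy)-5-(2-methylbut-3-en-2-yl)phenyl]-3-(2,4,6-trihydroxyphenyl)propane-1,3-dione (formed in step 6, not isolated) | O=C(CC(=O)c1c(O)cc(O)cc1O)c1cc(C(C)(C)C=C)c(OCOC)cc1OCOC | intermediate
13 | 2-[2,4-bis(methoxymethoxy)-5-(2-methylbut-3-en-2-yl)phenyl]-5,7-dihydroxy-4H-chromen-4-one | C=CC(C)(C)c1cc(-c2cc(=O)c3c(O)cc(O)cc3o2)c(OCOC)cc1OCOC | intermediate
14 | 2-[2,4-bis(methoxymethoxy)-5-(2-methylbut-3-en-2-yl)phenyl]-5-hydroxy-7-(methoxymethoxy)-4H-chromen-4-one | C=CC(C)(C)c1cc(-c2cc(=O)c3c(O)cc(OCOC)cc3o2)c(OCOC)cc1OCOC | intermediate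
15 | 2-[2,4-bis(methoxymethoxy)-5-(2-methylbut-3-en-2-yl)phenyl]-7-(methoxymethoxy)-5-(3-methylbut-2-enyloxy)-4H-chromen-4-one | C=CC(C)(C)c1cc(-c2cc(=O)c3c(OCC=C(C)C)cc(OCOC)cc3o2)c(OCOC)cc1OCOC | intermediate
16 | 2-[2,4-bis(methoxymethoxy)-5-(2-methylbut-3-en-2-yl)phenyl]-7-(methoxymethoxy)-6-(2-methylbut-3-en-2-yl)-6H-chromene-4,5-dione (racemic, formed in step 9, not isolated) | C=CC(C)(C)C1C(=O)C2=C(C=C1OCOC)OC(=CC2=O)c1cc(C(C)(C)C=C)c(OCOC)cc1OCOC | intermediate
17 | 2-[2,4-bis(methoxymethoxy)-5-(2-methylbut-3-en-2-yl)phenyl]-7-(methoxymethoxy)-8-(3-methylbut-2-enyl)-8H-chromene-4,5-dione (racemic, formed in step 9, not isolated) | CC(C)=CCC1C(OCOC)=CC(=O)C2=C1OC(=CC2=O)c1cc(C(C)(C)C=C)c(OCOC)cc1OCOC | intermediate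
18 | 2-[2,4-bis(methoxymethoxy)-5-(2-methylbut-3-en-2-yl)phenyl]-5-hydroxy-7-(methoxymethoxy)-8-(3-methylbut-2-enyl)-4H-chromen-4-one | C=CC(C)(C)c1cc(-c2cc(=O)c3c(O)cc(OCOC)c(CC=C(C)C)c3o2)c(OCOC)cc1OCOC | intermediate
19 | 2-[2,4-dihydroxy-5-(2-methylbut-3-en-2-yl)phenyl]-5,7-dihydroxy-8-(3-methylbut-2-enyl)-4H-chromen-4-one | C=CC(C)(C)c1cc(-c2cc(=O)c3c(O)cc(O)c(CC=C(C)C)c3o2)c(O)cc1O | target

## Step count and least certain steps

Total: 10 steps. Longest linear sequence: 10 steps (1 to 19); compounds 2, 8 and 10 enter without prior steps.

Step 6 (key step). The most likely failure is loss or transfer of the acetal groups in the hot, weakly acidic phenolic melt while ethanol and water are being released. A freed O2' would then capture the ketene, and a freed O4' would expose the dimethylallyl group to thermal rearrangement. Acylation could also stall at oxygen until the mixture degrades. The fallback builds the same pyranone from the other side at low temperature; it sets out from 7 and returns at 15, so steps 7 and 8 are not needed.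
- Purchased 2,4,6-trihydroxybenzoic acid F1 (also accessible from 10 by Kolbe–Schmitt carboxylation) would be converted with acetone, trifluoroacetic anhydride and trifluoroacetic acid into 5,7-dihydroxy-2,2-dimethyl-4H-1,3-benzodioxin-4-one F2.
- The non-chelated hydroxyl of F2 would be capped (MOMCl, i-Pr2NEt) to give 5-hydroxy-7-(methoxymethoxy)-2,2-dimethyl-4H-1,3-benzodioxin-4-one F3.
- The chelated hydroxyl of F3 would be alkylated with 2 (K2CO3, DMF) to give 7-(methoxymethoxy)-2,2-dimethyl-5-(3-methylbut-2-enyloxy)-4H-1,3-benzodioxin-4-one F4.
- The lithium enolate of 7 (LiHMDS, THF, −78 °C to rt, excess base) would open F4 at its carbonyl with loss of acetone. This gives 1-[2,4-bis(methoxymethoxy)-5-(2-methylbut-3-en-2-yl)phenyl]-3-[2-hydroxy-4-(methoxymethoxy)-6-(3-methylbut-2-enyloxy)phenyl]propane-1,3-dione F5.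
- The single free phenol of F5 would close onto the B-ring ketone under buffered acetic acid (AcOH, NaOAc, about 60 °C) to give 15.

Step 3. The risks are poor positional selectivity of the [3,3] shift (C3 against C5), onward abnormal-Claisen isomerisation or ring closure of the product phenol on prolonged heating, and hydrolytic loss of the O2 acetal before the shift, which would redirect the allyl group to C3. The fallback replaces the sigmatropic step by a cross-coupling; it sets out from 1 and returns at 7.
- Bromination of 1 at the doubly activated, unhindered C5 (NBS, MeCN, 0 °C) should give 1-(5-bromo-2,4-dihydroxyphenyl)ethanone F6.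
- Double protection (NaH, MOMCl) would give 1-[5-bromo-2,4-bis(methoxymethoxy)phenyl]ethanone F7.
- A γ-selective Suzuki–Miyaura coupling of F7 with 3-methylbut-2-enylboronic acid pinacol ester (Pd catalyst with a biarylphosphine ligand chosen for branched selectivity, K3PO4, aqueous THF) should attach the tertiary carbon and give 7.

Step 9. The risks are that dienone 16 enolises before the Cope shift, which would leave the allyl group on C6 in its inverted form, and that the Lewis acid cleaves the allyl ether. The fallback moves the allyl group through O7 instead of O5; it sets out from 13 and returns at 19.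
- The more acidic 7-OH of 13 would be converted by a Tsuji–Trost O-allylation (tert-butyl 2-methylbut-3-en-2-yl carbonate, Pd(PPh3)4, THF, 0 °C) into the tertiary ether 2-[2,4-bis(methoxymethoxy)-5-(2-methylbut-3-en-2-yl)phenyl]-5-hydroxy-7-(2-methylbut-3-en-2-yloxy)-4H-chromen-4-one F8.
- An aromatic Claisen rearrangement of F8 (toluene, about 110 °C) delivers the normal prenyl group directly to an ortho carbon. The product would be 2-[2,4-bis(methoxymethoxy)-5-(2-methylbut-3-en-2-yl)phenyl]-5,7-dihydroxy-8-(3-methylbut-2-enyl)-4H-chromen-4-one F9; the C6 isomer may have to be separated.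
- Acid exchange of the two remaining acetals, as in step 10, would give 19.

Step 10. The risk is protonation of the prenyl alkene with capture of the tertiary cation by the 7-OH or by solvent and, more slowly, the analogous closure of the 4'-OH onto the vinyl group. The fallback changes the protecting-group plan so that the last step uses fluoride; it sets out from 13 and returns at 19.
- The acetals would be removed from 13 while no prenyl group is present (HCl, MeOH) to give 2-[2,4-dihydroxy-5-(2-methylbut-3-en-2-yl)phenyl]-5,7-dihydroxy-4H-chromen-4-one F10.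
- Silylation of the three non-chelated hydroxyls (TBSCl, imidazole, DMF) would give 2-[2,4-bis(tert-butyldimethylsilyloxy)-5-(2-methylbut-3-en-2-yl)phenyl]-7-(tert-butyldimethylsilyloxy)-5-hydroxy-4H-chromen-4-one F11.
- Neutral Mitsunobu etherification of the 5-OH (3-methylbut-2-en-1-ol, PPh3, DIAD) would give 2-[2,4-bis(tert-butyldimethylsilyloxy)-5-(2-methylbut-3-en-2-yl)phenyl]-7-(tert-butyldimethylsilyloxy)-5-(3-methylbut-2-enyloxy)-4H-chromen-4-one F12.
- The europium-catalysed Claisen–Cope shift, as in step 9, would give 2-[2,4-bis(tert-butyldimethylsilyloxy)-5-(2-methylbut-3-en-2-yl)phenyl]-7-(tert-butyldimethylsilyloxy)-5-hydroxy-8-(3-methylbut-2-enyl)-4H-chromen-4-one F13.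
- Buffered fluoride (TBAF, AcOH, THF, 0 °C) would release 19.

## Further compounds

F1 | step 6 | 2,4,6-trihydroxybenzoic acid (purchased) | O=C(O)c1c(O)cc(O)cc1O
F2 | step 6 | 5,7-dihydroxy-2,2-dimethyl-4H-1,3-benzodioxin-4-one | CC1(C)OC(=O)c2c(O)cc(O)cc2O1
F3 | step 6 | 5-hydroxy-7-(methoxymethoxy)-2,2-dimethyl-4H-1,3-benzodioxin-4-one | CC1(C)OC(=O)c2c(O)cc(OCOC)cc2O1
F4 | step 6 | 7-(methoxymethoxy)-2,2-dimethyl-5-(3-methylbut-2-enyloxy)-4H-1,3-benzodioxin-4-one | CC1(C)OC(=O)c2c(OCC=C(C)C)cc(OCOC)cc2O1
F5 | step 6 | 1-[2,4-bis(methoxymethoxy)-5-(2-methylbut-3-en-2-yl)phenyl]-3-[2-hydroxy-4-(methoxymethoxy)-6-(3-methylbut-2-enyloxy)phenyl]propane-1,3-dione | O=C(CC(=O)c1c(O)cc(OCOC)cc1OCC=C(C)C)c1cc(C(C)(C)C=C)c(OCOC)cc1OCOC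
F6 | step 3 | 1-(5-bromo-2,4-dihydroxyphenyl)ethanone | CC(=O)c1cc(Br)c(O)cc1O
F7 | step 3 | 1-[5-bromo-2,4-bis(methoxymethoxy)phenyl]ethanone | CC(=O)c1cc(Br)c(OCOC)cc1OCOC
F8 | step 9 | 2-[2,4-bis(methoxymethoxy)-5-(2-methylbut-3-en-2-yl)phenyl]-5-hydroxy-7-(2-methylbut-3-en-2-yloxy)-4H-chromen-4-one | C=CC(C)(C)c1cc(-c2cc(=O)c3c(O)cc(OC(C)(C)C=C)cc3o2)c(OCOC)cc1OCOC
F9 | step 9 | 2-[2,4-bis(methoxymethoxy)-5-(2-methylbut-3-en-2-yl)phenyl]-5,7-dihydroxy-8-(3-methylbut-2-enyl)-4H-chromen-4-one | C=CC(C)(C)c1cc(-c2cc(=O)c3c(O)cc(O)c(CC=C(C)C)c3o2)c(OCOC)cc1OCOC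
F10 | step 10 | 2-[2,4-dihydroxy-5-(2-methylbut-3-en-2-yl)phenyl]-5,7-dihydroxy-4H-chromen-4-one | C=CC(C)(C)c1cc(-c2cc(=O)c3c(O)cc(O)cc3o2)c(O)cc1O
F11 | step 10 | 2-[2,4-bis(tert-butyldimethylsilyloxy)-5-(2-methylbut-3-en-2-yl)phenyl]-7-(tert-butyldimethylsilyloxy)-5-hydroxy-4H-chromen-4-one | C=CC(C)(C)c1cc(-c2cc(=O)c3c(O)cc(O[Si](C)(C)C(C)(C)C)cc3o2)c(O[Si](C)(C)C(C)(C)C)cc1O[Si](C)(C)C(C)(C)C
F12 | step 10 | 2-[2,4-bis(tert-butyldimethylsilyloxy)-5-(2-methylbut-3-en-2-yl)phenyl]-7-(tert-butyldimethylsilyloxy)-5-(3-methylbut-2-enyloxy)-4H-chromen-4-one | C=CC(C)(C)c1cc(-c2cc(=O)c3c(OCC=C(C)C)cc(O[Si](C)(C)C(C)(C)C)cc3o2)c(O[Si](C)(C)C(C)(C)C)cc1O[Si](C)(C)C(C)(C)C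
F13 | step 10 | 2-[2,4-bis(tert-butyldimethylsilyloxy)-5-(2-methylbut-3-en-2-yl)phenyl]-7-(tert-butyldimethylsilyloxy)-5-hydroxy-8-(3-methylbut-2-enyl)-4H-chromen-4-one | C=CC(C)(C)c1cc(-c2cc(=O)c3c(O)cc(O[Si](C)(C)C(C)(C)C)c(CC=C(C)C)c3o2)c(O[Si](C)(C)C(C)(C)C)cc1O[Si](C)(C)C(C)(C)C
A1 | alternative 1 | 2-ethynyl-5,7-bis(methoxymethoxy)-8-(3-methylbut-2-enyl)-4H-chromen-4-one | C#Cc1cc(=O)c2c(OCOC)cc(OCOC)c(CC=C(C)C)c2o1
A2 | alternative 1 | 1-methoxy-5,5-dimethyl-1,3-bis(trimethylsilyloxy)hepta-1,3,6-triene (double-bond geometry not specified) | COC(O[Si](C)(C)C)=CC(O[Si](C)(C)C)=CC(C)(C)C=C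
A3 | alternative 1 | 2-[2,4-dihydroxy-5-(2-methylbut-3-en-2-yl)phenyl]-5,7-bis(methoxymethoxy)-8-(3-methylbut-2-enyl)-4H-chromen-4-one | C=CC(C)(C)c1cc(-c2cc(=O)c3c(OCOC)cc(OCOC)c(CC=C(C)C)c3o2)c(O)cc1O
A4 | alternative 2 | methyl 9-[2,4-bis(methoxymethoxy)-5-(2-methylbut-3-en-2-yl)phenyl]-3,5,7,9-tetraoxononanoate | COC(=O)CC(=O)CC(=O)CC(=O)CC(=O)c1cc(C(C)(C)C=C)c(OCOC)cc1OCOC
A5 | alternative 2 | 1-[2,4-bis(methoxymethoxy)-5-(2-methylbut-3-en-2-yl)phenyl]-3-(2,4,6-trihydroxyphenyl)propane-1,3-dione (identical with 12) | O=C(CC(=O)c1c(O)cc(O)cc1O)c1cc(C(C)(C)C=C)c(OCOC)cc1OCOC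
A6 | alternative 3 | 2-iodo-3,5-bis(methoxymethoxy)-6-(3-methylbut-2-enyl)phenol | Oc1c(I)c(OCOC)cc(OCOC)c1CC=C(C)C
A7 | alternative 3 | 1-ethynyl-2,4-bis(methoxymethoxy)-5-(2-methylbut-3-en-2-yl)benzene | C#Cc1cc(C(C)(C)C=C)c(OCOC)cc1OCOC
A8 | alternative 3 | 1-[2-hydroxy-4,6-bis(methoxymethoxy)-3-(3-methylbut-2-enyl)phenyl]-3-[2,4-bis(methoxymethoxy)-5-(2-methylbut-3-en-2-yl)phenyl]prop-2-yn-1-one | O=C(C#Cc1cc(C(C)(C)C=C)c(OCOC)cc1OCOC)c1c(O)c(CC=C(C)C)c(OCOC)cc1OCOC
A9 | alternative 3 | 2-[2,4-bis(methoxymethoxy)-5-(2-methylbut-3-en-2-yl)phenyl]-5,7-bis(methoxymethoxy)-8-(3-methylbut-2-enyl)-4H-chromen-4-one | C=CC(C)(C)c1cc(-c2cc(=O)c3c(OCOC)cc(OCOC)c(CC=C(C)C)c3o2)c(OCOC)cc1OCOC
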